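The runs are simulated for substances that don't exist; noise was put on by code.

At 4.0 h, how much target does the larch flask hold, and which option adds most?

| setting | larch | ash | flask |
|---|---|---|---|
| substrate | 0.11 M | 0.11 M | 0.11 M |
| coupling partner | 0.077 M | 0.077 M | 0.0770 M |
| free catalyst | 11 mM | 11 mM | 11 mM |
| temperature | 70 °C | 76 °C | 70 °C |
| remark | the very flask that is asked about, followed so far | run made earlier |  |
| time |  |  | 4.0 h |

| run | time / h | target / % |
|---|---|---|
| larch | 0.250 | 16.9 |
| larch | 0.833 | 26.5 |
| larch | 1.33 | 28.5 |
| larch | 2.50 | 27.5 |
| larch | 3.00 | 27.5 |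
| ash | 0.250 | 22.4 |
| ash | 0.833 | 29.7 |
| ash | 1.33 | 30.1 |
| ash | 2.50 | 31.1 |
| ash | 3.00 | 30.3 |

(standard deviation of a reading: 0.5 percentage points)

- amber: at 4.0 h raise the temperature by 15 K, then wait 80 min
- grey: at 4.0 h take out 90 % of the target then present, then wait 80 min
- blue: at 4.0 h add free catalyst, 50.0 % of the amount charged, then wait 80 min
- green: change nothing and wait 80 min more
- teal: at 4.0 h add coupling partner, 100 % of the amount charged, then wait 80 min

1. target, in percent of the substrate first charged, at 4.0 h
2. the option that brings most further target ("none" if no option brings more than 2 percentage points) (amber / grey / blue / green / teal / none)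
3. target present, with what was taken out counted in, in percent of the substrate first charged, after blue
4. target present, with what was taken out counted in, in percent of the substrate first charged, after green

- what is taken out of target is counted as made
- additions bring no volume worth counting

I go down the ladder of time scales in the larch run, then count.

| rung | time | larch flask |
|---|---|---|
| rise | 0.250 h | target 16.9 %, climbing |
| stall | 1.33 h | target 28.5 %, flat from here |
| last reading | 3.00 h | target 27.5 % |

The three flat readings average 27.8 %. Against that plateau the gap has a half-life near 0.185 h, far shorter than the wait to 4.0 h, so the flask should long have stood still by then.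

Why does it stand? Coupling partner, the limiting reagent, allows 70.0 %. Counting target as the one product, the free fractions are 0.722 of substrate and 0.602 of partner. The catalyst has made 2.78 turnovers, if it makes target at all. The ash run stalls as well. Either the catalyst dies or a balance is reached (thermodynamic control), and these readings don't choose.

I bet on the balance, because it lets me reckon green, blue, teal and grey. The stall quotient is target over free substrate times free partner, in fractions, divided by the partner charge: 8.32 M⁻¹.

So I say 27.8 % now, and green and blue add nothing, as neither moves the fractions. Teal lifts the partner fraction to 1.60, and the quotient then returns after 18 percentage points more target. Grey reckons to 13 points. Amber I can't reckon. I pick teal.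

The forecast, betting on catalyst death, says 27.9 % now, blue best, 36 % after blue and 27.9 % after green: “so only fresh catalyst helps”.

The flask gives 27.3 %, with teal best at 15 points; blue ends at 26.6 % and green at 26.9 %.

    substrate + coupling partner ⇌ target (K = 32.0 M⁻¹, k = 0.00420 M⁻¹ s⁻¹, Ea = 77.0 kJ mol⁻¹, ΔH = −17.0 kJ mol⁻¹)
    substrate + coupling partner ⇌ isomer of the product (K = 33.0 M⁻¹, k = 0.00200 M⁻¹ s⁻¹, Ea = 77.0 kJ mol⁻¹, ΔH = −87.0 kJ mol⁻¹)
    target + free catalyst ⇌ isomer of the product + free catalyst, rate k3*[free catalyst]*[target] forward; the back reaction follows from the equilibrium constant (k = 0.0210 M⁻¹ s⁻¹, Ea = 76.0 kJ mol⁻¹)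
    substrate + free catalyst → spent catalyst A (k = 7.50 × 10⁻⁴ M⁻¹ s⁻¹, Ea = 88.0 kJ mol⁻¹)
    free catalyst → spent catalyst B (k = 2.10 × 10⁻⁴ s⁻¹, Ea = 110 kJ mol⁻¹)
    (constants at 70 °C)

Up to 2.00 h, while free catalyst fell to 15.8 %, substrate and partner coupled into target and into isomer of the product, leaving substrate at 46.1 % and partner at 25.3 %. From there to 4.00 h they barely moved, ending at 45.0 % and 24.1 % with isomer at 25.8 %, and the quotient on these amounts is 32.7 M⁻¹.

For a neighbour charged with 0.31 M of partner, that recounted quotient, with isomer again matching target, gives 46.6 %. The computed flask holds 46.6 % of target and 45.9 % of isomer.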